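**Retrosynthetic overview**
- Feature: ring A is a fully substituted benzene. C6‑OMe and C7‑OMe sit side by side between oxygen‑bearing C5 and C8. These four carbons (C5–C6–C7–C8) are the four carbons of dimethyl squarate, laid against the C4a–C8a edge of pyranone ring C.
- End game: hydrogenolysis of the 3',5'‑benzyl ethers, preceded by methylation of the free 8‑OH of a 5,8‑hydroquinone whose 5‑OH is chelated to the C4 carbonyl.
- Key disconnection, bond C8–C8a: ring A arises by thermal ring expansion of a 4‑hydroxy‑4‑(4‑pyranonyl)‑2,3‑dimethoxycyclobutenone.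
- Bond C5–C4a comes from a 5‑magnesiated 2‑aryl‑4‑pyranone and dimethyl squarate. Ring C comes from the ring B aroyl chloride and the enolate of 3‑iodo‑4‑methoxybut‑3‑en‑2‑one, followed by acid closure.
- Order of rings: B is bought, C is closed second, A is closed last.

Key step: step 8

Remark: iodine is placed on the four‑carbon ketone before ring C is closed, because iodination of the finished 2‑aryl‑4‑pyranone would have to distinguish C5 from C3 and from the activated C2'/C6' positions of ring B; the enol‑ether geometry drawn for the acyclic iodides is lost on ring closure.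

**Step 1**
Reactants: 1 methyl 3,5-dihydroxy-4-methoxybenzoate
Product: 2 methyl 3,5-bis(benzyloxy)-4-methoxybenzoate
Conditions: BnBr (2.3 equiv), K2CO3 (3 equiv), DMF, 60 °C
Reagents that add atoms: benzyl bromide, BrCc1ccccc1
Why: Williamson ether synthesis on both phenoxides; benzyl is chosen because it withstands amide base, acid, the magnesium reagent and 140 °C and still leaves by hydrogenolysis at the end.

**Step 2**
Reactants: 2 methyl 3,5-bis(benzyloxy)-4-methoxybenzoate
Product: 3 3,5-bis(benzyloxy)-4-methoxybenzoic acid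
Conditions: LiOH, THF/MeOH/H2O, 50 °C; then 1 M HCl
Reagents that add atoms: lithium hydroxide, [Li+].[OH-]
Why: Saponification (acyl–oxygen cleavage by hydroxide) of an unhindered methyl benzoate, with the aryl benzyl and methyl ethers inert to base.

**Step 3**
Reactants: 3 3,5-bis(benzyloxy)-4-methoxybenzoic acid
Product: 4 3,5-bis(benzyloxy)-4-methoxybenzoyl chloride
Conditions: (COCl)2, cat. DMF, CH2Cl2, 0 °C → rt
Reagents that add atoms: oxalyl chloride, O=C(Cl)C(=O)Cl
Why: Acid chloride formation through the Vilsmeier-type chloroiminium salt, which runs under conditions that leave the ethers alone.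

**Step 4**
Reactants: 5 (E)-4-methoxybut-3-en-2-one
Product: 6 (Z)-3-iodo-4-methoxybut-3-en-2-one
Conditions: NIS (1.05 equiv), MeCN, 0 °C → rt, dark
Reagents that add atoms: N-iodosuccinimide, O=C1CCC(=O)N1I
Why: Electrophilic α-iodination of a vinylogous ester, a known reaction of β-alkoxy enones, in which electrophilic iodine adds at C3 (the only carbon made nucleophilic by the methoxy group) and the C3 proton is then lost; the isomer with OMe trans to acetyl is expected, but the geometry is of no consequence.

**Step 5**
Reactants: 6 (Z)-3-iodo-4-methoxybut-3-en-2-one; 4 3,5-bis(benzyloxy)-4-methoxybenzoyl chloride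
Product: 8 (Z)-1-[3,5-bis(benzyloxy)-4-methoxyphenyl]-4-iodo-5-methoxypent-4-ene-1,3-dione (largely enolized), via lithium enolate 7 (not isolated)
Conditions: 6 (2.0 equiv), LiN(SiMe3)2 (2.05 equiv), THF, −78 °C; then 4 (1.0 equiv), −78 → −30 °C; AcOH quench
Reagents that add atoms: none
Why: Claisen-type C-acylation of the kinetic cross-conjugated lithium enolate of a 4-methoxybutenone with an aroyl chloride, the standard entry to 2-substituted 4-pyranones; the methyl group is the only enolizable site, the second equivalent of enolate takes up the acidic diketone proton, and the hindered amide leaves the carbon–iodine bond alone at −78 °C.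

**Step 6**
Reactants: 8 (Z)-1-[3,5-bis(benzyloxy)-4-methoxyphenyl]-4-iodo-5-methoxypent-4-ene-1,3-dione
Product: 9 2-[3,5-bis(benzyloxy)-4-methoxyphenyl]-5-iodo-4H-pyran-4-one
Conditions: TFA (2 equiv), CH2Cl2, 0 °C → rt
Reagents that add atoms: none
Why: Acid-catalysed cyclocondensation in which the enol oxygen of the aroyl ketone adds to the methoxy-bearing carbon (6-endo oxa-Michael addition) and methanol is lost, so that iodine ends up on C5 next to unsubstituted C6 by connectivity alone.

**Step 7**
Reactants: 9 2-[3,5-bis(benzyloxy)-4-methoxyphenyl]-5-iodo-4H-pyran-4-one; 10 dimethyl squarate (3,4-dimethoxycyclobut-3-ene-1,2-dione)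
Product: 12 rac-4-{6-[3,5-bis(benzyloxy)-4-methoxyphenyl]-4-oxo-4H-pyran-3-yl}-4-hydroxy-2,3-dimethoxycyclobut-2-en-1-one, via pyranonylmagnesium chloride 11 (not isolated)
Conditions: i-PrMgCl·LiCl (1.05 equiv), THF, −40 °C, 30 min; then 10 (1.2 equiv), −40 → −10 °C; sat. aq. NH4Cl; acid-free work-up
Reagents that add atoms: none
Why: Iodine–magnesium exchange of the kind established for α-iodo-β-heteroatom enones (5-iodo-1,3-dioxin-4-ones, 5-iodouracils) should outrun attack on the pyranone, which has no enolizable hydrogen, and the alkenylmagnesium then adds 1,2 to one of the two equivalent squarate carbonyls as other organometallics do; the carbinol stereocentre forms as a racemate, which does not matter because it becomes planar C5 in step 8.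

**Step 8**
Reactants: 12 rac-4-{6-[3,5-bis(benzyloxy)-4-methoxyphenyl]-4-oxo-4H-pyran-3-yl}-4-hydroxy-2,3-dimethoxycyclobut-2-en-1-one
Product: 15 3',5'-bis(benzyloxy)-5,8-dihydroxy-6,7,4'-trimethoxyflavone, via dienylketene 13 (not isolated), via cyclohexadienone 14 (not isolated)
Conditions: degassed p-xylene (0.02 M), 138 °C, Ar
Reagents that add atoms: none
Why: Moore rearrangement: at about 140 °C the bond between the carbonyl carbon and the carbinol carbon of the cyclobutenone breaks in a conrotatory four-electron opening in which the donor hydroxyl turns outward and the pyranonyl group inward, which gives (Z)-dienylketene 13 with the pyranone C5=C6 bond lying next to the ketene carbon. Ring A then closes by a disrotatory six-electron electrocyclization that joins the ketene carbon to pyranone C6 (bond C8–C8a, six-membered carbocycle) to give cyclohexadienone 14, and transfer of the C8a hydrogen to the C8 oxygen (enolization) makes the ring aromatic. The closest known reactions are the thermal ring expansions of squarate-derived 4-alkenyl-, 4-aryl- and 4-heteroaryl-4-hydroxycyclobutenones to hydroquinones, and the pyranone alkene gives up far less aromatic stabilization on closure than the benzene rings that take part in them. No stereocentre has to be controlled, since the carbinol carbon of 12 and C8a of 14 both become planar. Regiochemistry follows from connectivity, because the carbinol carbon hangs on pyranone C5, whose only alkene partner is C6, so the carbinol carbon becomes C5 (free OH), the two methoxy carbons become C6 and C7 and the ketene carbon becomes C8 (free OH); the hydrogen bond from the enol OH of 13 to the C4 carbonyl holds just the s-cis rotamer that points C6 at the ketene. The step needs closure to outrun lactonization and ketene capture, which outward rotation of the hydroxyl, high dilution and an aprotic solvent secure, and degassing under argon keeps the hydroquinone from going to the quinone.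

**Step 9**
Reactants: 15 3',5'-bis(benzyloxy)-5,8-dihydroxy-6,7,4'-trimethoxyflavone
Product: 16 3',5'-bis(benzyloxy)-5-hydroxy-6,7,8,4'-tetramethoxyflavone
Conditions: Me2SO4 (1.05 equiv), K2CO3 (1.2 equiv), degassed acetone, reflux, Ar
Reagents that add atoms: dimethyl sulfate, COS(=O)(=O)OC
Why: Selective Williamson-type O-methylation, since the 8-OH is a free phenol while the 5-OH is tied up in a six-membered hydrogen bond to the C4 carbonyl and is not methylated by one equivalent of reagent with a weak base, the classical behaviour of 5-hydroxyflavones.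

**Step 10**
Reactants: 16 3',5'-bis(benzyloxy)-5-hydroxy-6,7,8,4'-tetramethoxyflavone
Product: 17 Gardenin E (5,3',5'-trihydroxy-6,7,8,4'-tetramethoxyflavone)
Conditions: H2 (1 atm), 10% Pd/C, EtOAc/MeOH, rt
Reagents that add atoms: none
Why: Catalytic hydrogenolysis of the two aryl benzyl ethers, under which the methyl ethers, the phenols and the conjugated C2=C3 bond of the flavone persist at one atmosphere and room temperature.

**Compound list**
1 | methyl 3,5-dihydroxy-4-methoxybenzoate | COC(=O)c1cc(O)c(OC)c(O)c1 | starting material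
2 | methyl 3,5-bis(benzyloxy)-4-methoxybenzoate | COC(=O)c1cc(OCc2ccccc2)c(OC)c(OCc2ccccc2)c1 | intermediate
3 | 3,5-bis(benzyloxy)-4-methoxybenzoic acid | OC(=O)c1cc(OCc2ccccc2)c(OC)c(OCc2ccccc2)c1 | intermediate
4 | 3,5-bis(benzyloxy)-4-methoxybenzoyl chloride | ClC(=O)c1cc(OCc2ccccc2)c(OC)c(OCc2ccccc2)c1 | intermediate
5 | (E)-4-methoxybut-3-en-2-one | CO/C=C/C(C)=O | starting material
6 | (Z)-3-iodo-4-methoxybut-3-en-2-one | CO/C=C(\I)C(C)=O | intermediate
7 | lithium (Z)-3-iodo-4-methoxybuta-1,3-dien-2-olate (not isolated) | CO/C=C(\I)C(=C)[O-].[Li+] | intermediate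
8 | (Z)-1-[3,5-bis(benzyloxy)-4-methoxyphenyl]-4-iodo-5-methoxypent-4-ene-1,3-dione | CO/C=C(\I)C(=O)CC(=O)c1cc(OCc2ccccc2)c(OC)c(OCc2ccccc2)c1 | intermediate
9 | 2-[3,5-bis(benzyloxy)-4-methoxyphenyl]-5-iodo-4H-pyran-4-one | O=c1cc(-c2cc(OCc3ccccc3)c(OC)c(OCc3ccccc3)c2)occ1I | intermediate
10 | dimethyl squarate | COC1=C(OC)C(=O)C1=O | starting material
11 | {6-[3,5-bis(benzyloxy)-4-methoxyphenyl]-4-oxo-4H-pyran-3-yl}magnesium chloride (not isolated) | O=c1cc(-c2cc(OCc3ccccc3)c(OC)c(OCc3ccccc3)c2)occ1[Mg]Cl | intermediate
12 | rac-4-{6-[3,5-bis(benzyloxy)-4-methoxyphenyl]-4-oxo-4H-pyran-3-yl}-4-hydroxy-2,3-dimethoxycyclobut-2-en-1-one (racemic) | COC1=C(OC)C(O)(c2coc(-c3cc(OCc4ccccc4)c(OC)c(OCc4ccccc4)c3)cc2=O)C1=O | intermediate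
13 | (Z)-4-hydroxy-2,3-dimethoxy-4-(6-aryl-4-oxo-4H-pyran-3-yl)buta-1,3-dien-1-one, aryl = 3,5-bis(benzyloxy)-4-methoxyphenyl (dienylketene, not isolated) | O=C=C(OC)/C(OC)=C(/O)c1coc(-c2cc(OCc3ccccc3)c(OC)c(OCc3ccccc3)c2)cc1=O | intermediate
14 | rac-2-[3,5-bis(benzyloxy)-4-methoxyphenyl]-5-hydroxy-6,7-dimethoxy-8aH-chromene-4,8-dione (racemic, not isolated) | COC1=C(OC)C(=O)C2OC(c3cc(OCc4ccccc4)c(OC)c(OCc4ccccc4)c3)=CC(=O)C2=C1O | intermediate
15 | 3',5'-bis(benzyloxy)-5,8-dihydroxy-6,7,4'-trimethoxyflavone | O=c1cc(-c2cc(OCc3ccccc3)c(OC)c(OCc3ccccc3)c2)oc2c(O)c(OC)c(OC)c(O)c12 | intermediate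
16 | 3',5'-bis(benzyloxy)-5-hydroxy-6,7,8,4'-tetramethoxyflavone | O=c1cc(-c2cc(OCc3ccccc3)c(OC)c(OCc3ccccc3)c2)oc2c(OC)c(OC)c(OC)c(O)c12 | intermediate
17 | Gardenin E | COc1c(O)cc(-c2cc(=O)c3c(O)c(OC)c(OC)c(OC)c3o2)cc1O | target

**Step count**
Total step count: 10.
Longest linear sequence: 9 (steps 1–3 and 5–10; step 4 is a one-step branch).

**Steps most likely to fail**

Step 8.
- What may go wrong: the ketene may form but close slowly, because its partner C6 is the electron-poor β-carbon of a vinylogous ester. Reversion to the cyclobutenone, lactonization after inward rotation of the hydroxyl, ketene oligomerization and air oxidation of the hydroquinone would then erode the step.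
- Fallback: it sets out from acid chloride 4 and comes back at hydroquinone 15, building ring A from a bought arene and adding the C8 oxygen last.
- Commercial 1-(6-hydroxy-2,3,4-trimethoxyphenyl)ethan-1-one F1 is O-aroylated with 4 in pyridine to 2-acetyl-3,4,5-trimethoxyphenyl 3,5-bis(benzyloxy)-4-methoxybenzoate F2.
- Baker–Venkataraman rearrangement (KOH, pyridine, 50 °C) gives 1-[3,5-bis(benzyloxy)-4-methoxyphenyl]-3-(6-hydroxy-2,3,4-trimethoxyphenyl)propane-1,3-dione F3.
- Cyclodehydration with catalytic p-TsOH in warm toluene gives 3',5'-bis(benzyloxy)-5,6,7,4'-tetramethoxyflavone F4.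
- One equivalent of BCl3 in CH2Cl2 at −78 °C, held in a chelate between the C4 carbonyl and the 5-methoxy oxygen, cleaves that ether only. The benzyl ethers have no neighbouring carbonyl. The product is 3',5'-bis(benzyloxy)-5-hydroxy-6,7,4'-trimethoxyflavone F5.
- Elbs persulfate oxidation (K2S2O8, aqueous KOH/pyridine) attacks C8, the position para to the 5-phenoxide and the only free carbon of ring A. It gives potassium 3',5'-bis(benzyloxy)-5-hydroxy-6,7,4'-trimethoxyflavon-8-yl sulfate F6, and warm dilute HCl hydrolyses this to 15.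

Step 7.
- What may go wrong: the isopropyl reagent may attack C6 or C2 of the pyranone in competition with exchange. The magnesiated pyranone may ring-open by β-elimination of the ring oxygen, since the metal and O1 lie trans across C5=C6. Addition of this stabilized carbanion to the squarate may also be sluggish.
- Fallback: it sets out from iodide 9 and comes back at cyclobutenol 12. The carbanion is no longer made by exchange with an alkylmagnesium but by oxidative insertion, and it is delivered as a zinc reagent to a Lewis-acid-activated squarate.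
- Zn dust with LiCl in THF at 25 °C inserts into the carbon–iodine bond to give {6-[3,5-bis(benzyloxy)-4-methoxyphenyl]-4-oxo-4H-pyran-3-yl}zinc iodide F7. This reagent is formed with no alkyl nucleophile present and should not ring-open at room temperature.
- MgCl2 (1 equiv) and 10 are then added. MgCl2 activates the strained 1,2-dione carbonyl for 1,2-addition, as it does in additions of organozinc halides to ketones, and an NH4Cl quench gives 12.

Step 5.
- What may go wrong: O-acylation may take the place of C-acylation. The enolate may lose hydrogen iodide or iodine. Proton exchange between product and enolate may stop conversion.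
- Fallback: it sets out from 4 and 5 and comes back at iodopyranone 9, with iodine introduced after ring closure instead of before it.
- The parent ketone 5 is deprotonated with LiN(SiMe3)2 to lithium (E)-4-methoxybuta-1,3-dien-2-olate F8, which is acylated with 4 to (E)-1-[3,5-bis(benzyloxy)-4-methoxyphenyl]-5-methoxypent-4-ene-1,3-dione F9.
- TFA closes F9 to 2-[3,5-bis(benzyloxy)-4-methoxyphenyl]-4H-pyran-4-one F10.
- Iodine in pyridine/CH2Cl2 (nucleophile-assisted α-iodination of enones) gives 9. Pyridine can add only to unsubstituted C6, so the resulting enolate is iodinated at C5 before pyridine is expelled. The reagent is too weak an electrophile to touch ring B.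

**Further compounds**
F1 | step 8 | 1-(6-hydroxy-2,3,4-trimethoxyphenyl)ethan-1-one (purchased) | CC(=O)c1c(O)cc(OC)c(OC)c1OC
F2 | step 8 | 2-acetyl-3,4,5-trimethoxyphenyl 3,5-bis(benzyloxy)-4-methoxybenzoate | CC(=O)c1c(OC(=O)c2cc(OCc3ccccc3)c(OC)c(OCc3ccccc3)c2)cc(OC)c(OC)c1OC
F3 | step 8 | 1-[3,5-bis(benzyloxy)-4-methoxyphenyl]-3-(6-hydroxy-2,3,4-trimethoxyphenyl)propane-1,3-dione | O=C(CC(=O)c1cc(OCc2ccccc2)c(OC)c(OCc2ccccc2)c1)c1c(O)cc(OC)c(OC)c1OC
F4 | step 8 | 3',5'-bis(benzyloxy)-5,6,7,4'-tetramethoxyflavone | O=c1cc(-c2cc(OCc3ccccc3)c(OC)c(OCc3ccccc3)c2)oc2cc(OC)c(OC)c(OC)c12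
F5 | step 8 | 3',5'-bis(benzyloxy)-5-hydroxy-6,7,4'-trimethoxyflavone | O=c1cc(-c2cc(OCc3ccccc3)c(OC)c(OCc3ccccc3)c2)oc2cc(OC)c(OC)c(O)c12
F6 | step 8 | potassium 3',5'-bis(benzyloxy)-5-hydroxy-6,7,4'-trimethoxyflavon-8-yl sulfate | [K+].O=c1cc(-c2cc(OCc3ccccc3)c(OC)c(OCc3ccccc3)c2)oc2c(OS(=O)(=O)[O-])c(OC)c(OC)c(O)c12
F7 | step 7 | {6-[3,5-bis(benzyloxy)-4-methoxyphenyl]-4-oxo-4H-pyran-3-yl}zinc iodide | O=c1cc(-c2cc(OCc3ccccc3)c(OC)c(OCc3ccccc3)c2)occ1[Zn]I
F8 | step 5 | lithium (E)-4-methoxybuta-1,3-dien-2-olate | CO/C=C/C(=C)[O-].[Li+]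
F9 | step 5 | (E)-1-[3,5-bis(benzyloxy)-4-methoxyphenyl]-5-methoxypent-4-ene-1,3-dione | CO/C=C/C(=O)CC(=O)c1cc(OCc2ccccc2)c(OC)c(OCc2ccccc2)c1
F10 | step 5 | 2-[3,5-bis(benzyloxy)-4-methoxyphenyl]-4H-pyran-4-one | O=c1ccoc(-c2cc(OCc3ccccc3)c(OC)c(OCc3ccccc3)c2)c1
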